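I began with an easy subtraction on the oak run, and the pool that subtraction reveals is the thing to watch.

in all of them: starting material 0.050 M

| flask | partner | protic impurity | temperature | remark | time |
|---|---|---|---|---|---|
| oak | 2.5 equiv | 0.015 M | 20 °C | the very flask that is asked about, followed so far |  |
| larch | 2.5 equiv | 0.015 M | 15 °C | run made earlier |  |
| flask | 2.50 equiv | 0.0150 M | 20 °C |  | 3.0 h |

- oak (time / h: target / %, starting material / %): 0.417: 43, 40; 0.833: 65, 15; 1.33: 70, 6; 1.50: 75, 5; 2.00: 79, 2; 2.50: 80, 5; 3.00: 79, 2
- larch (time / h: target / %, starting material / %): 0.417: 29, 60; 0.833: 48, 37; 1.33: 61, 20; 1.50: 64, 15; 2.00: 66, 6; 2.50: 69, 8; 3.00: 73, 3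

(readings scatter by 2 percentage points)

- Wednesday's: at 3.0 h add partner, 100% of the amount charged, then wait 3.0 h
- Saturday's: change nothing and wait 3.0 h more
- Tuesday's: at 3.0 h take out 90% of the target then present, then wait 3.0 h
- Thursday's: at 3.0 h raise the temperature by 15 K, then wait 3.0 h

* target, in percent of the starting material first charged, at 3.0 h
* the option that brings most further target ("none" if no option brings more than 2 percentage points) (Wednesday's / Saturday's / Tuesday's / Thursday's / none)
* target present, with what was taken out counted in, in percent of the starting material first charged, after Wednesday's
* target present, with what was taken out counted in, in percent of the starting material first charged, after Tuesday's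

- target taken out counts as made
- on the list of suspects stand: starting material -> target; intermediate A <-> intermediate B; partner + protic impurity -> quenched reagent; 2 partner -> self-condensation product; starting material + partner <-> intermediate A
- additions bring no volume worth counting

1. At 0.417 h the oak run had used 60.0% of its starting material, yet target stood at 43%, so 17.0% lay elsewhere.

2. I followed one molecule of starting material. It either turns into target or binds partner and is parked as intermediate A or B. The odds of the fork, target gained over material parked in the first reading (a selectivity factor), read 2.53 in oak, so the direct share was 71.7%. The larch run read 2.64, close to oak. Partner enters the parking step and not the direct one, so at fixed temperature I took the odds as going inversely with free partner, and I took the oak reading as the odds at the full charge of partner.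

3. Time: one pass would park 28.3% of what reacts, but the last 3 oak readings average 79.3% target and leave 17.7% parked, a factor 0.624. If the pool shrinks by that factor again, Saturday's brings 6.7 percentage points, and I committed to 79.3% now.

4. Target removal: target stands on no way back, so Tuesday's should equal Saturday's, about 86.0% counted in.

5. Partner: Wednesday's lowers the odds for each returning molecule, so I expected a smaller gain than Saturday's.

6. Temperature: at 0.833 h oak's starting material had decayed 1.91 times as far as larch's, about twice. Taking 3 such steps for 15 K, and assuming the pool speeds up alike, Thursday's brings 17 points, my best option.

The forecast gave 79% at the asked time, Thursday's as the best option, 80% after Wednesday's and 81% after Tuesday's, with “Waiting gives about 1–2 points”, so my waiting gain stood higher.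

The flask gave 81.9%, and Thursday's won with 17 points, against 6.2 points for Saturday's, 6.2 points for Tuesday's, which ended at 88.1% counted in, and 5.4 points for Wednesday's, which ended at 87.3%. At 3.00 h the free partner stood at 50.9% of its charge. Carried there, the odds become 4.97, a share of 83.2% for a returning molecule, while Wednesday's addition lowers them to 1.68, a share of 62.7%.

    starting material → target (k = 4.60 × 10⁻⁴ /s, Ea = 80.0 kJ/mol)
    intermediate A ⇌ intermediate B (K = 0.580, k = 2.50 × 10⁻⁴ /s, Ea = 97.0 kJ/mol, ΔH = −49.0 kJ/mol)
    partner + protic impurity → quenched reagent (k = 0.0150 /M/s, Ea = 59.0 kJ/mol)
    2 partner → self-condensation product (k = 2.70 × 10⁻⁴ /M/s, Ea = 61.0 kJ/mol)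
    starting material + partner ⇌ intermediate A (K = 20.0 /M, k = 0.00150 /M/s, Ea = 60.0 kJ/mol, ΔH = −20.0 kJ/mol)
    (constants at 20 °C)

In the neighbour flask with 6.20 equiv of partner, the odds at the full charge scale to 1.02, so one pass would send 49.3% of the charge to target. That neighbour computed at 66.3% target, more than one pass gives and less than the flask's 81.9%, with 19.2% as intermediate A and 12.0% as intermediate B.

(The runs were generated by integration with made-up constants; the scatter is artificial.)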